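If these flasks are run again, what to watch is how much Q goes to J while Z comes down, so we follow one Q molecule through its forks: to Z giving L, to E giving G, or by itself to J.

| setting | winter | autumn | dusk | midnight | south-west | north-east | east | south-east |
|---|---|---|---|---|---|---|---|---|
| Z | 0.40 M | 0.40 M | 0.40 M | 0.80 M | 0.40 M (in portions, 5, over 30 s) | 0.40 M | 0.40 M | 0.40 M (fed, over 30 s) |
| Q | 0.80 M | 0.54 M | 1.2 M | 0.80 M | 0.800 M | 0.800 M | 0.800 M | 0.800 M |
| E | 0.40 M | 0.40 M | 0.40 M | 0.40 M | 0.400 M | 0.400 M | 0.400 M (fed, over 30 s) | 0.400 M |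
| X | 25 mM | 25 mM | 25 mM | 25 mM | 25 mM | 25 mM | 25 mM | 25 mM |
| remark | run made earlier | run made earlier | run made earlier | run made earlier | first portion at the start, last at 30 s | everything together at the start | all else is in the flask from the start; the feed brings no volume worth counting | all else is in the flask from the start; the feed brings no volume worth counting |
| time |  |  |  |  | 2.5 min | 2.5 min | 2.5 min | 2.5 min |

winter run (percent of the Z charged)

| time / min | L / % | Z / % |
|---|---|---|
| 0.167 | 74.9 | 24.0 |
| 0.500 | 80.6 | 18.9 |
| 0.833 | 81.5 | 17.2 |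
| 1.33 | 80.6 | 18.8 |
| 2.00 | 81.8 | 19.2 |
| 2.50 | 80.3 | 18.4 |

autumn run (percent of the Z charged)

| time / s | L / % | Z / % |
|---|---|---|
| 20.0 | 46.6 | 54.4 |
| 40.0 | 45.4 | 51.4 |
| 60.0 | 46.3 | 53.4 |
| 80.0 | 48.9 | 54.2 |
| 90.0 | 47.4 | 52.6 |
| 120 | 48.1 | 51.9 |

dusk run (percent of the Z charged)

| time / s | L / % | Z / % |
|---|---|---|
| 10.0 | 97.4 | 4.1 |
| 15.0 | 99.2 | 1.3 |
| 25.0 | 99.7 | 0 |
| 40.0 | 99.8 | 1.8 |
| 80.0 | 101.4 | 0 |
| 120 | 99.1 | 0.9 |

midnight run (percent of the Z charged)

| time / s | L / % | Z / % |
|---|---|---|
| 10.0 | 52.5 | 48.9 |
| 30.0 | 53.1 | 46.2 |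
| 60.0 | 53.7 | 46.5 |
| 80.0 | 53.9 | 45.6 |
| 120 | 53.0 | 46.5 |

(each reading ± 1 percentage point)

- steps that have been proposed: Z + Q + X -> X + L; Q -> J; E + Q + X -> X + G

* the best flask by amount of L, in percent of the Z charged; "all alike" if 1.5 percentage points covers them all (south-west / north-east / east / south-east / all alike)
* amount of L at the end, in percent of the Z charged, south-west
* amount of L at the end, in percent of the Z charged, north-east
* amount of L at the end, in percent of the Z charged, east
* amount of L at the end, in percent of the Z charged, south-east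

Winter stands flat from 0.500 min on, with L averaging 81.0% and Z 18.5%, which we read as Q being the limiting reagent. Taking G at the full charge of E gives J in winter:

c_J = 0.80 M − 0.40 M − 0.324 M = 0.0762 M

If the steps to L and J are both first order in Q, X is unchanged and Z is in from the start, each unit of ln c_Z lost costs the same Q to J. We call this price the toll T, which is also the c_Z at which a Q molecule has even chances of L and J:

T = 0.0762 M / ln 5.41 = 0.0451 M

Now the ladder, fastest first. E beats Z: autumn averages Z 53.0% and L 47.1%, the toll charges 0.0287 M to J, and G gets 0.323 M, so in ln c the fall of E runs ahead of that of Z: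

ratio = 2.59

Next comes Z against J: of the Q molecules that E does not take, at c_Z equal to the charge 0.40 M one goes to J with chance 10.1%, and with c_Z below T that chance passes even. Last comes the standstill: dusk already reads L at 97.4% after 10.0 s, far earlier than 2.5 min. So in south-west and south-east, where Z is spread over 30 s, we expect E to take its 0.400 M first, leaving 0.400 M of Q to be shared between L and J.

The forecast gives 53% for south-west, 81% for north-east, 98% for east and 52% for south-east, with east best, holding for south-east and south-west that “E burns 0.40 M of Q within seconds”. We price its east figure ourselves: bringing Z down to 2.00% costs 0.177 M of J, and with L at 0.392 M this asks for 0.569 M of the 0.800 M charged.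

East gives 97.8% of L, above south-west at 51.4%, north-east at 80.8% and south-east at 49.5%, so east leads as forecast. At 2.50 min east holds Z at 2.17% and Q at 0% of its charge.

    Z + Q + X → X + L (k = 34.0 M⁻² s⁻¹)
    Q → J (k = 0.0430 s⁻¹)
    E + Q + X → X + G (k = 83.9 M⁻² s⁻¹)

The toll from winter, put on that Z in east, charges 0.173 M to J, and the J standing in east at 2.50 min is 0.194 M.

Readings and results come from a simulation from invented constants; scatter was added.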